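**Strategy.** The plan hinges on the C4 carbonyl of ring C: a lone one-carbon unit flanked by C4a of ring A and by C3, which carries a methoxy group, so this carbon can be delivered as carbon monoxide. One palladium-catalysed three-component coupling joins a ring A aryl iodide (iodine at the future C4a, the future O1 masked as a MOM ether on C8a), CO and the enolate of a ring B methoxymethyl ketone (future C2 and C3). It forms C4a–C4 and C4–C3 and delivers the whole carbon skeleton as an open 2-methoxy-1,3-diketone. MOM on ring A and benzyl on ring B are orthogonal, so acid can close ring C through O1–C2 in one sense only, before hydrogenolysis.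

Key step: step 5

Remark: the target is achiral; flavone numbering is used (ring C: O1, C2, C3, C4; ring A: C4a to C8a; ring B: C1' to C6').

**Step 1**
Reactants: 1 2,3-dimethoxyphenol
Product: 2 1,2-dimethoxy-3-(methoxymethoxy)benzene
Conditions: MOMCl, K2CO3, acetone, 0 °C → rt
Reagents that add atoms: chloromethyl methyl ether, COCCl
Why: Williamson-type O-alkylation of the phenol with the reactive α-chloro ether (MOM protection) should proceed cleanly and installs the directing group for step 2.

**Step 2**
Reactants: 2 1,2-dimethoxy-3-(methoxymethoxy)benzene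
Product: 4 1-iodo-3,4-dimethoxy-2-(methoxymethoxy)benzene, via aryllithium 3 (not isolated)
Conditions: n-BuLi, TMEDA, Et2O, 0 °C → rt; then I2, THF, −78 °C → rt; aq. Na2S2O3 work-up
Reagents that add atoms: iodine, [I][I]
Why: Directed ortho-metalation, in which the MOM acetal (a stronger director than OMe) steers n-BuLi to its only free ortho position, the future C4a, and iodine traps the aryllithium.

**Step 3**
Reactants: 5 2-methoxyhydroquinone
Product: 6 1,4-bis(benzyloxy)-2-methoxybenzene
Conditions: BnBr, K2CO3, DMF, 60 °C, under N2
Reagents that add atoms: benzyl bromide, BrCc1ccccc1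
Why: Williamson ether synthesis on both phenols, run under nitrogen so that the hydroquinone is not oxidised to the quinone before it is alkylated.

**Step 4**
Reactants: 6 1,4-bis(benzyloxy)-2-methoxybenzene; 7 methoxyacetyl chloride
Product: 8 1-[2,5-bis(benzyloxy)-4-methoxyphenyl]-2-methoxyethanone
Conditions: SnCl4 (1.2 equiv), CH2Cl2, −20 → 0 °C; then cold 1 M HCl
Reagents that add atoms: none
Why: Friedel–Crafts acylation, in which the position para to the methoxy group and ortho to a benzyloxy group is the most activated unhindered site of the 1,2,4-trioxygenated ring, and SnCl4 at low temperature should be mild enough to leave the benzyl ethers in place.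

**Step 5**
Reactants: 4 1-iodo-3,4-dimethoxy-2-(methoxymethoxy)benzene; 8 1-[2,5-bis(benzyloxy)-4-methoxyphenyl]-2-methoxyethanone; 9 carbon monoxide
Product: 12 1-[2,5-bis(benzyloxy)-4-methoxyphenyl]-3-[3,4-dimethoxy-2-(methoxymethoxy)phenyl]-2-methoxypropane-1,3-dione, via sodium enolate 10 (not isolated), via sodium diketonate 11 (not isolated)
Conditions: 8 (2 equiv) pre-enolised with NaN(SiMe3)2 (2 equiv), THF, 0 °C; then 4, Pd(dba)2 (5 mol%), Xantphos (6 mol%), CO (1 atm), 1,4-dioxane, 80 °C; AcOH quench, 0 °C (surplus 8 recovered)
Reagents that add atoms: none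
Why: Zerovalent palladium carrying Xantphos inserts into the carbon–iodine bond of 4, CO inserts into the aryl–palladium bond, and the catalyst-bound aroyl group is passed to the carbon of sodium enolate 10 by reductive elimination, which makes C4a–C4 and C4–C3 in one catalytic cycle; a second equivalent of 10 deprotonates the product to diketonate 11, which shields it from retro-Claisen cleavage until the AcOH quench. The closest known reaction type is the palladium-catalysed carbonylative α-arylation of aryl alkyl ketones with aryl iodides to give 1,3-diketones. No ring is closed here. The only new stereocentre, the CH(OMe) carbon between the two carbonyls, is enolisable, forms as a racemate and becomes the sp2 carbon C3 in step 6, so it needs no control. The step needs CO insertion to beat direct α-arylation, C- to beat O-acylation and a single site of enolisation: the CO atmosphere with the wide-bite-angle diphosphine and the ortho-OMOM group slow direct aryl–enolate coupling relative to insertion, the sodium enolate reacts at carbon at the acyl–palladium centre, and 8 has α-hydrogens only at its CH2(OMe) carbon. The MOM, benzyl and methyl ethers are inert to the base and to the catalyst.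

**Step 6**
Reactants: 12 1-[2,5-bis(benzyloxy)-4-methoxyphenyl]-3-[3,4-dimethoxy-2-(methoxymethoxy)phenyl]-2-methoxypropane-1,3-dione
Product: 14 2-[2,5-bis(benzyloxy)-4-methoxyphenyl]-3,7,8-trimethoxy-4H-chromen-4-one, via phenolic diketone 13 (not isolated)
Conditions: HCl (3 M in MeOH), 60 °C
Reagents that add atoms: none
Why: Acid-catalysed methanolysis of the MOM acetal frees the ring A phenol in 13, which adds to the ring B carbonyl (6-exo-trig, O1–C2) and loses water to give the aromatic 4-pyranone, the cyclodehydration that ends Baker–Venkataraman-type flavone syntheses, while the benzylated ring B oxygens leave only this sense of closure open.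

**Step 7**
Reactants: 14 2-[2,5-bis(benzyloxy)-4-methoxyphenyl]-3,7,8-trimethoxy-4H-chromen-4-one
Product: 15 diplotrin A, 2-(2,5-dihydroxy-4-methoxyphenyl)-3,7,8-trimethoxy-4H-chromen-4-one
Conditions: H2 (1 atm), 10% Pd/C, EtOAc–MeOH, rt; filtration under argon
Reagents that add atoms: none
Why: Catalytic hydrogenolysis of the two aryl benzyl ethers should leave the methyl ethers and the tetrasubstituted, vinylogous-ester C2=C3 bond of the chromone untouched at 1 atm.

**Compound list**

1 | 2,3-dimethoxyphenol | COc1cccc(O)c1OC | starting material
2 | 1,2-dimethoxy-3-(methoxymethoxy)benzene | COCOc1cccc(OC)c1OC | intermediate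
3 | [3,4-dimethoxy-2-(methoxymethoxy)phenyl]lithium (not isolated) | [Li]c1ccc(OC)c(OC)c1OCOC | intermediate
4 | 1-iodo-3,4-dimethoxy-2-(methoxymethoxy)benzene | COCOc1c(I)ccc(OC)c1OC | intermediate
5 | 2-methoxyhydroquinone (2-methoxybenzene-1,4-diol) | COc1cc(O)ccc1O | starting material
6 | 1,4-bis(benzyloxy)-2-methoxybenzene | COc1cc(OCc2ccccc2)ccc1OCc1ccccc1 | intermediate
7 | methoxyacetyl chloride | COCC(=O)Cl | starting material
8 | 1-[2,5-bis(benzyloxy)-4-methoxyphenyl]-2-methoxyethanone | COCC(=O)c1cc(OCc2ccccc2)c(OC)cc1OCc1ccccc1 | intermediate
9 | carbon monoxide | [C-]#[O+] | starting material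
10 | sodium 1-[2,5-bis(benzyloxy)-4-methoxyphenyl]-2-methoxyethenolate (enolate of 8; geometry not defined; not isolated) | COC=C([O-])c1cc(OCc2ccccc2)c(OC)cc1OCc1ccccc1.[Na+] | intermediate
11 | sodium enolate of diketone 12 (not isolated) | COCOc1c(C(=O)C(OC)=C([O-])c2cc(OCc3ccccc3)c(OC)cc2OCc2ccccc2)ccc(OC)c1OC.[Na+] | intermediate
12 | 1-[2,5-bis(benzyloxy)-4-methoxyphenyl]-3-[3,4-dimethoxy-2-(methoxymethoxy)phenyl]-2-methoxypropane-1,3-dione (racemic, enolisable) | COCOc1c(C(=O)C(OC)C(=O)c2cc(OCc3ccccc3)c(OC)cc2OCc2ccccc2)ccc(OC)c1OC | intermediate
13 | 1-[2,5-bis(benzyloxy)-4-methoxyphenyl]-3-(2-hydroxy-3,4-dimethoxyphenyl)-2-methoxypropane-1,3-dione (racemic, enolisable; not isolated) | COc1ccc(C(=O)C(OC)C(=O)c2cc(OCc3ccccc3)c(OC)cc2OCc2ccccc2)c(O)c1OC | intermediate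
14 | 2-[2,5-bis(benzyloxy)-4-methoxyphenyl]-3,7,8-trimethoxy-4H-chromen-4-one | COc1cc(OCc2ccccc2)c(-c2oc3c(OC)c(OC)ccc3c(=O)c2OC)cc1OCc1ccccc1 | intermediate
15 | diplotrin A, 2-(2,5-dihydroxy-4-methoxyphenyl)-3,7,8-trimethoxy-4H-chromen-4-one (achiral) | COc1cc(O)c(-c2oc3c(OC)c(OC)ccc3c(=O)c2OC)cc1O | target

**Total step count:** 7
**Longest linear sequence:** 5 steps (steps 1, 2, 5, 6, 7 or steps 3, 4, 5, 6, 7)

**Steps most likely to fail**

1. Step 5. The coupling may run without CO uptake (direct α-arylation), the catalyst may stall at oxidative addition into the electron-rich iodide under CO, or the enolate may be acylated at oxygen. The fallback makes the same two bonds one after the other, with C4 coming from DMF instead of CO. It sets out from 2 and 8 and comes back at 12. Compound 2 would be lithiated as in step 2 to aryllithium 3, which would be quenched with DMF in place of iodine to give 3,4-dimethoxy-2-(methoxymethoxy)benzaldehyde F1. Sodium enolate 10, made from 8 with NaN(SiMe3)2 in THF at −78 °C, would add to F1 in an aldol reaction, and a cold AcOH quench should give 1-[2,5-bis(benzyloxy)-4-methoxyphenyl]-3-[3,4-dimethoxy-2-(methoxymethoxy)phenyl]-3-hydroxy-2-methoxypropan-1-one F2 as a mixture of diastereomers, which does not matter. Oxidation of F2 with Dess–Martin periodinane (NaHCO3, CH2Cl2, rt) should give 12, ready for step 6.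

2. Step 4. The Lewis acid may chelate the new ketone and strip the neighbouring benzyl ether, or the methoxyacetyl cation may lose CO and alkylate the ring instead of acylating it. The fallback avoids Lewis acid altogether. It sets out from 6 and comes back at 8. N-Bromosuccinimide (MeCN, 0 °C) should brominate 6 para to the methoxy group to give 1,4-bis(benzyloxy)-2-bromo-5-methoxybenzene F3. Bromine–lithium exchange with n-BuLi (THF, −78 °C) would give [2,5-bis(benzyloxy)-4-methoxyphenyl]lithium F4. Acylation of F4 with the Weinreb amide N,2-dimethoxy-N-methylacetamide, which stops at the ketone stage, should give 8.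

3. Step 7. Hydrogenation may partly saturate the C2=C3 bond of the chromone or stall at the hindered 2'-benzyl ether, and the freed hydroquinone may be oxidised by air while the catalyst is filtered off. The fallback is a non-reductive Lewis-acid debenzylation. It sets out from 14 and comes back at 15, and it makes no new compound (F0). BCl3 with pentamethylbenzene as benzyl-cation scavenger (CH2Cl2, −78 °C, methanol quench) should cleave both benzyl ethers while the aryl methyl ethers and the 3-methoxy group survive the short, cold exposure.

**Further compounds**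

F1 | step 5 | 3,4-dimethoxy-2-(methoxymethoxy)benzaldehyde | COCOc1c(C=O)ccc(OC)c1OC
F2 | step 5 | 1-[2,5-bis(benzyloxy)-4-methoxyphenyl]-3-[3,4-dimethoxy-2-(methoxymethoxy)phenyl]-3-hydroxy-2-methoxypropan-1-one (racemic mixture of diastereomers; both stereocentres are lost on oxidation) | COCOc1c(C(O)C(OC)C(=O)c2cc(OCc3ccccc3)c(OC)cc2OCc2ccccc2)ccc(OC)c1OC
F3 | step 4 | 1,4-bis(benzyloxy)-2-bromo-5-methoxybenzene | COc1cc(OCc2ccccc2)c(Br)cc1OCc1ccccc1
F4 | step 4 | [2,5-bis(benzyloxy)-4-methoxyphenyl]lithium | [Li]c1cc(OCc2ccccc2)c(OC)cc1OCc1ccccc1
F0 | step 7 | none | none
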